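The pyranone ring (O1, C2, C3, C4, C4a, C8a) is traced back to a benzofuran-3(2H)-one whose C2 carries the methyl group and a 1-hydroxyethyl group. Ionisation of the derived triflate makes the ketone carbon, which is bonded to C4a and becomes C4, shift from C2 to the carbinol carbon (future C3); the lone pair of O1 stabilises the cation at C2. One operation thus enlarges the five-membered ring to the 2,3-dimethylchromone with both methyl groups in place. The furanone oxygen is the lactone oxygen of an (R)-4-propyldihydrocoumarin, which fixes the regiochemistry; asymmetric CuH reduction then sets C2 and C3, and debenzylation and C6-prenylation finish the route.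

Key step: step 5

Assumption: 3,5-bis(benzyloxy)phenol is taken as commercially available, and the ligand enantiomer of step 6 is the one that delivers hydride to the face of C2 that gives (2S).

Step 1
Reactants: 1 3,5-bis(benzyloxy)phenol; 2 (E)-hex-2-enal
Product: 4 (4R)-5,7-bis(benzyloxy)-4-propyl-3,4-dihydro-2H-chromen-2-one, via lactol 3 (not isolated)
Conditions: (S)-α,α-diphenylprolinol trimethylsilyl ether (20 mol %), PhCO2H (20 mol %), toluene, 0 °C; then Dess–Martin periodinane, NaHCO3, CH2Cl2, 23 °C
Reagents that add atoms: none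
Why: Organocatalytic Friedel–Crafts alkylation/hemiacetalisation cascade through the (E)-iminium ion of 2 followed by lactol oxidation: the diphenyl(silyloxy)methyl group of the (S)-catalyst shields one face of the β-carbon, the phenol ortho carbon adds to the open face and by the usual shielding model sets the (R)-centre at C4, and Dess–Martin oxidation converts the lactol into the lactone.

Step 2
Reactants: 4 (4R)-5,7-bis(benzyloxy)-4-propyl-3,4-dihydro-2H-chromen-2-one; 5 2-bromopropanoic acid (racemic)
Product: 7 (2RS)-2-{3,5-bis(benzyloxy)-2-[(3R)-1-methoxy-1-oxohexan-3-yl]phenoxy}propanoic acid, via sodium phenoxide ester 6 (not isolated)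
Conditions: NaOMe (2.6 equiv), MeOH, 23 °C; then 5 (1.5 equiv), 65 °C; 1 M HCl
Reagents that add atoms: sodium methoxide, [Na+].[O-]C
Why: Methoxide opens the aryl lactone (transesterification) and releases the lactone oxygen as the only phenoxide of the molecule, which is O-alkylated by the α-bromocarboxylate (Williamson ether synthesis), so that the oxygen next to the side chain is the one that becomes O1; the new α-aryloxy centre is formed without control because it is lost again in steps 3 to 5.

Step 3
Reactants: 7 (2RS)-2-{3,5-bis(benzyloxy)-2-[(3R)-1-methoxy-1-oxohexan-3-yl]phenoxy}propanoic acid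
Product: 9 methyl (3R)-3-[(2RS)-4,6-bis(benzyloxy)-2-methyl-3-oxo-2,3-dihydro-1-benzofuran-7-yl]hexanoate, via mixed anhydride 8 (not isolated)
Conditions: (CF3CO)2O, CH2Cl2, 0 → 23 °C; aq. NaHCO3
Reagents that add atoms: none
Why: Intramolecular Friedel–Crafts acylation of the mixed trifluoroacetic anhydride at the only free carbon ortho to the ether oxygen closes the benzofuran-3(2H)-one, the very electron-rich ring needing no Lewis acid; C2 stays enolisable and stereorandom.

Step 4
Reactants: 9 methyl (3R)-3-[(2RS)-4,6-bis(benzyloxy)-2-methyl-3-oxo-2,3-dihydro-1-benzofuran-7-yl]hexanoate; 10 acetaldehyde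
Product: 11 methyl (3R)-3-[4,6-bis(benzyloxy)-2-(1-hydroxyethyl)-2-methyl-3-oxo-2,3-dihydro-1-benzofuran-7-yl]hexanoate (mixture of the four diastereomers at C2 and the carbinol carbon)
Conditions: LiN(SiMe3)2, THF, −78 °C; then 10; AcOH, −78 °C
Reagents that add atoms: none
Why: Aldol addition of the lithium enolate of 9 to acetaldehyde at C2 gives the quaternary centre that carries the future C3 carbon; the two new stereocentres are left uncontrolled because both carbons become sp2 in step 5, and the cold acidic quench prevents retro-aldol cleavage.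

Step 5
Reactants: 11 methyl (3R)-3-[4,6-bis(benzyloxy)-2-(1-hydroxyethyl)-2-methyl-3-oxo-2,3-dihydro-1-benzofuran-7-yl]hexanoate
Product: 13 methyl (3R)-3-[5,7-bis(benzyloxy)-2,3-dimethyl-4-oxo-4H-chromen-8-yl]hexanoate, via triflate 12 (not isolated)
Conditions: Tf2O, 2,6-lutidine, CH2Cl2, −78 → 23 °C
Reagents that add atoms: none
Why: Proposed new method: the secondary triflate 12 ionises with concerted 1,2-shift of the furanone ketone carbon from C2 to the carbinol carbon (the migrating C–C bond lies anti-periplanar to the C–OTf bond), driven by the lone pair of the ring oxygen, to give a 4-oxochromenylium ion that loses the proton of the new C3 to the base and so delivers the chromone. The closest known reaction types are the Cargill 1,2-acyl shift of β,γ-unsaturated ketones, the semipinacol ring expansion and, in radical form, the Dowd–Beckwith ring expansion. No new ring bond is closed: the five-membered furanone ring is enlarged to the six-membered pyranone ring by migration of its own endocyclic C3–C2 bond, which inserts the carbinol carbon between the ketone carbon and C2. No stereocentre is created, since C2 and C3 become sp2 and the (R)-centre of the side chain is not touched, so all four diastereomers of 11 converge. The step needs acyl migration in preference to methyl migration, to elimination towards the 2-vinyl compound and to retro-aldol cleavage; the higher migratory aptitude of acyl, the oxocarbenium stabilisation by O1, the non-enolisable quaternary C2 and the prior conversion of the hydroxyl group into a triflate under a hindered base secure this.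

Step 6
Reactants: 13 methyl (3R)-3-[5,7-bis(benzyloxy)-2,3-dimethyl-4-oxo-4H-chromen-8-yl]hexanoate
Product: 14 methyl (3R)-3-[(2S,3S)-5,7-bis(benzyloxy)-2,3-dimethyl-4-oxo-3,4-dihydro-2H-chromen-8-yl]hexanoate
Conditions: Cu(OAc)2 (5 mol %), the appropriate DTBM-SEGPHOS enantiomer (5.5 mol %), (EtO)2MeSiH, t-BuOH, toluene, 0 → 23 °C; then p-TsOH·H2O (cat.), toluene, 40 °C
Reagents that add atoms: none
Why: Copper hydride-catalysed asymmetric 1,4-reduction (conjugate hydrosilylation with protonation by t-BuOH): the chiral bisphosphine-bound CuH adds hydride to one face of C2 and sets (2S), and acid-catalysed enolisation then equilibrates C3 to the more stable trans isomer (2S,3S) without opening the C2–O1 bond.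

Step 7
Reactants: 14 methyl (3R)-3-[(2S,3S)-5,7-bis(benzyloxy)-2,3-dimethyl-4-oxo-3,4-dihydro-2H-chromen-8-yl]hexanoate
Product: 15 methyl (3R)-3-[(2S,3S)-5,7-dihydroxy-2,3-dimethyl-4-oxo-3,4-dihydro-2H-chromen-8-yl]hexanoate
Conditions: H2 (1 atm), Pd/C (10 %), EtOAc, 23 °C
Reagents that add atoms: none
Why: Catalytic hydrogenolysis of the two benzyl ethers, which leaves the aryl ketone, the methyl ester and the three stereocentres untouched because neither acid nor base is present.

Step 8
Reactants: 15 methyl (3R)-3-[(2S,3S)-5,7-dihydroxy-2,3-dimethyl-4-oxo-3,4-dihydro-2H-chromen-8-yl]hexanoate; 16 1-bromo-3-methylbut-2-ene (prenyl bromide)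
Product: 17 methyl (3R)-3-[(2S,3S)-5,7-dihydroxy-2,3-dimethyl-6-(3-methylbut-2-en-1-yl)-4-oxo-3,4-dihydro-2H-chromen-8-yl]hexanoate (CNP0068017.2)
Conditions: NaOMe (1.1 equiv), MeOH, 0 °C; then 16; aq. NH4Cl
Reagents that add atoms: none
Why: Base-mediated C-alkylation of the phloroglucinol-type phenoxide by the allylic bromide (C-prenylation) at C6, the only unsubstituted ring carbon, the protic solvent favouring C- over O-alkylation; no stereocentre is formed and enolisation at C3 can only return the preferred trans ring.

Compound list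
1 | 3,5-bis(benzyloxy)phenol | Oc1cc(OCc2ccccc2)cc(OCc2ccccc2)c1 | starting material
2 | (E)-hex-2-enal | CCC/C=C/C=O | starting material
3 | (4R)-5,7-bis(benzyloxy)-4-propyl-3,4-dihydro-2H-chromen-2-ol (lactol, both anomers) | CCC[C@@H]1CC(O)Oc2cc(OCc3ccccc3)cc(OCc3ccccc3)c21 | intermediate
4 | (4R)-5,7-bis(benzyloxy)-4-propyl-3,4-dihydro-2H-chromen-2-one | CCC[C@@H]1CC(=O)Oc2cc(OCc3ccccc3)cc(OCc3ccccc3)c21 | intermediate
5 | 2-bromopropanoic acid (racemic) | CC(Br)C(=O)O | starting material
6 | sodium 3,5-bis(benzyloxy)-2-[(3R)-1-methoxy-1-oxohexan-3-yl]phenolate | CCC[C@H](CC(=O)OC)c1c([O-])cc(OCc2ccccc2)cc1OCc1ccccc1.[Na+] | intermediate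
7 | (2RS)-2-{3,5-bis(benzyloxy)-2-[(3R)-1-methoxy-1-oxohexan-3-yl]phenoxy}propanoic acid | CCC[C@H](CC(=O)OC)c1c(OC(C)C(=O)O)cc(OCc2ccccc2)cc1OCc1ccccc1 | intermediate
8 | mixed anhydride of 7 with trifluoroacetic acid | CCC[C@H](CC(=O)OC)c1c(OC(C)C(=O)OC(=O)C(F)(F)F)cc(OCc2ccccc2)cc1OCc1ccccc1 | intermediate
9 | methyl (3R)-3-[(2RS)-4,6-bis(benzyloxy)-2-methyl-3-oxo-2,3-dihydro-1-benzofuran-7-yl]hexanoate | CCC[C@H](CC(=O)OC)c1c2OC(C)C(=O)c2c(OCc2ccccc2)cc1OCc1ccccc1 | intermediate
10 | acetaldehyde | CC=O | starting material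
11 | methyl (3R)-3-[4,6-bis(benzyloxy)-2-(1-hydroxyethyl)-2-methyl-3-oxo-2,3-dihydro-1-benzofuran-7-yl]hexanoate (four diastereomers at C2 and the carbinol carbon) | CCC[C@H](CC(=O)OC)c1c2OC(C)(C(C)O)C(=O)c2c(OCc2ccccc2)cc1OCc1ccccc1 | intermediate
12 | trifluoromethanesulfonate of 11 at the carbinol oxygen | CCC[C@H](CC(=O)OC)c1c2OC(C)(C(C)OS(=O)(=O)C(F)(F)F)C(=O)c2c(OCc2ccccc2)cc1OCc1ccccc1 | intermediate
13 | methyl (3R)-3-[5,7-bis(benzyloxy)-2,3-dimethyl-4-oxo-4H-chromen-8-yl]hexanoate | CCC[C@H](CC(=O)OC)c1c(OCc2ccccc2)cc(OCc2ccccc2)c2c1oc(C)c(C)c2=O | intermediate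
14 | methyl (3R)-3-[(2S,3S)-5,7-bis(benzyloxy)-2,3-dimethyl-4-oxo-3,4-dihydro-2H-chromen-8-yl]hexanoate | CCC[C@H](CC(=O)OC)c1c(OCc2ccccc2)cc(OCc2ccccc2)c2c1O[C@@H](C)[C@H](C)C2=O | intermediate
15 | methyl (3R)-3-[(2S,3S)-5,7-dihydroxy-2,3-dimethyl-4-oxo-3,4-dihydro-2H-chromen-8-yl]hexanoate | CCC[C@H](CC(=O)OC)c1c(O)cc(O)c2c1O[C@@H](C)[C@H](C)C2=O | intermediate
16 | 1-bromo-3-methylbut-2-ene (prenyl bromide) | CC(C)=CCBr | starting material
17 | methyl (3R)-3-[(2S,3S)-5,7-dihydroxy-2,3-dimethyl-6-(3-methylbut-2-en-1-yl)-4-oxo-3,4-dihydro-2H-chromen-8-yl]hexanoate | CCC[C@H](CC(=O)OC)c1c(O)c(CC=C(C)C)c(O)c2c1O[C@@H](C)[C@H](C)C2=O | target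

Total step count: 8. Longest linear sequence: 8 steps (1 to 17).

Steps most likely to fail

Step 5 (Proposed new method). The triflate may eliminate towards the 2-vinyl compound, a methyl group may migrate in place of the acyl carbon, or retro-aldol cleavage may outrun triflation. The fallback uses known radical chemistry and sets out from 11. The alcohol is acylated with PhOC(S)Cl (pyridine, DMAP, CH2Cl2) to the O-phenyl thionocarbonate of 11, F1. Slow addition of Bu3SnH with AIBN in toluene at 110 °C generates the secondary radical. This radical adds to the ketone carbon, and the cyclopropyloxy radical opens by cleavage of the bond between the ketone carbon and C2 (Dowd–Beckwith ring expansion, with Barton–McCombie radical generation). Hydrogen transfer then gives methyl (3R)-3-[5,7-bis(benzyloxy)-2,3-dimethyl-4-oxo-3,4-dihydro-2H-chromen-8-yl]hexanoate as a mixture of ring stereoisomers, F2. Dehydrogenation with iodine (I2, catalytic) in DMSO at 120 °C comes back to the route at 13.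

Step 6. Hydride transfer to the tetrasubstituted, electron-rich enone may be slow, and the facial selectivity at C2 may be poor. The fallback sets out from 13 and replaces catalyst control by separation with recycling. Conjugate reduction with LiBH(s-Bu)3 (THF, −78 °C) and the same acid equilibration should give 14 together with its ring diastereomer methyl (3R)-3-[(2R,3R)-5,7-bis(benzyloxy)-2,3-dimethyl-4-oxo-3,4-dihydro-2H-chromen-8-yl]hexanoate, F3. The two trans compounds are diastereomers because of the side-chain centre and are separated by preparative HPLC. F3 is returned to 13 by dehydrogenation (I2, DMSO, 120 °C) and reduced again. The fallback comes back to the route at 14.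

Step 8. O-alkylation or double alkylation with dearomatisation may compete with C6-alkylation, and base-induced opening of the C2–O1 bond may erode C2. The fallback is neutral and sets out from 15. Palladium-catalysed O-alkylation with tert-butyl 2-methylbut-3-en-2-yl carbonate (Pd(PPh3)4, THF, 0 °C) at the non-chelated 7-hydroxyl gives methyl (3R)-3-[(2S,3S)-5-hydroxy-2,3-dimethyl-7-[(2-methylbut-3-en-2-yl)oxy]-4-oxo-3,4-dihydro-2H-chromen-8-yl]hexanoate, F4. Aromatic Claisen rearrangement (toluene, 110 °C) moves the allyl unit to C6, the only free ortho carbon, as the 3-methylbut-2-enyl group. The fallback comes back to the route at 17.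

Further compounds
F1 | step 5 | methyl (3R)-3-[4,6-bis(benzyloxy)-2-methyl-3-oxo-2-{1-[(phenoxycarbonothioyl)oxy]ethyl}-2,3-dihydro-1-benzofuran-7-yl]hexanoate | CCC[C@H](CC(=O)OC)c1c2OC(C)(C(C)OC(=S)Oc3ccccc3)C(=O)c2c(OCc2ccccc2)cc1OCc1ccccc1
F2 | step 5 | methyl (3R)-3-[5,7-bis(benzyloxy)-2,3-dimethyl-4-oxo-3,4-dihydro-2H-chromen-8-yl]hexanoate (mixture of ring stereoisomers) | CCC[C@H](CC(=O)OC)c1c(OCc2ccccc2)cc(OCc2ccccc2)c2c1OC(C)C(C)C2=O
F3 | step 6 | methyl (3R)-3-[(2R,3R)-5,7-bis(benzyloxy)-2,3-dimethyl-4-oxo-3,4-dihydro-2H-chromen-8-yl]hexanoate | CCC[C@H](CC(=O)OC)c1c(OCc2ccccc2)cc(OCc2ccccc2)c2c1O[C@H](C)[C@@H](C)C2=O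
F4 | step 8 | methyl (3R)-3-[(2S,3S)-5-hydroxy-2,3-dimethyl-7-[(2-methylbut-3-en-2-yl)oxy]-4-oxo-3,4-dihydro-2H-chromen-8-yl]hexanoate | CCC[C@H](CC(=O)OC)c1c(OC(C)(C)C=C)cc(O)c2c1O[C@@H](C)[C@H](C)C2=O
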